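**Assumption:** the target, octadecyl 2,3-dihydroxybenzoate, has no stereocentre, so it is achiral and no stereocontrol is needed.

**Retrosynthetic overview**
- The only strategic bond is the ester C(=O)O–CH2 bond; cutting it gives a 2,3-dihydroxybenzoate anion and an octadecyl electrophile.
- Both fragments are commercial: 2,3-dihydroxybenzoic acid and 1-bromooctadecane.
- No ring is formed; the benzene ring is bought with the 1,2,3-substitution pattern in place.
- No protecting groups: hydrogencarbonate ionises only the carboxylic acid, so the catechol stays as the neutral, poorly nucleophilic phenol.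

**Route**

Step 1
Reactants: 1 2,3-dihydroxybenzoic acid (1.2 equiv); 2 1-bromooctadecane (1.0 equiv)
Product: 4 octadecyl 2,3-dihydroxybenzoate (gentiside E), via potassium 2,3-dihydroxybenzoate 3 (not isolated)
Conditions: KHCO3 (1.2 equiv), DMF, N2, 70 °C, 12 h; then dilute aq. HCl, EtOAc extraction, aq. NaHCO3 wash, silica gel chromatography
Reagents that add atoms: KHCO3 (potassium hydrogencarbonate), [K+].OC(=O)[O-] — supplies only the K+ of intermediate 3; every heavy atom of 4 comes from 1 and 2
Why: This is an SN2 O-alkylation of a carboxylate (carboxylate esterification with a primary alkyl bromide): KHCO3 deprotonates the acid (pKa about 3) but not the catechol OH groups (pKa about 10 and higher), so only the carboxylate attacks the unhindered bromide, and no stereocentre is created.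

Checks on this step:
- Atom balance: C7H6O4 (1) + C18H37Br (2) + KHCO3 gives C25H42O4 (4) + KBr + CO2 + H2O.
- The product has the octadecyl ester and free OH groups at C2 and C3, matching the target SMILES.
- The catechol is protected from air oxidation by the N2 atmosphere and the weak base.
- The slight excess of acid 1 suppresses over-alkylation and is removed in the NaHCO3 wash.

**Compound list**
1 | 2,3-dihydroxybenzoic acid | OC(=O)c1cccc(O)c1O | starting material
2 | 1-bromooctadecane | CCCCCCCCCCCCCCCCCCBr | starting material
3 | potassium 2,3-dihydroxybenzoate | [K+].[O-]C(=O)c1cccc(O)c1O | intermediate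
4 | octadecyl 2,3-dihydroxybenzoate (gentiside E) | CCCCCCCCCCCCCCCCCCOC(=O)c1cccc(O)c1O | target

**Total step count:** 1
**Longest linear sequence:** 1 step

**Steps most likely to fail**
The route has a single step, so step 1 is the only one that can be named.

Step 1 risks: competing ether formation at a phenol (mainly the less hindered 3-OH), air oxidation of the catechol in warm basic DMF, or sluggish conversion of the waxy bromide.

Fallback for step 1: it sets out from compound 1 and comes back to the route at compound 4. The approach changes from chemoselective alkylation of the unprotected acid to a protected-catechol sequence. Compound 1 is perbenzylated with benzyl bromide and K2CO3 in DMF at 60 °C to give benzyl 2,3-bis(benzyloxy)benzoate F1. The benzyl ester alone is saponified with NaOH in MeOH/THF/water at 50 °C and acidified with HCl to give 2,3-bis(benzyloxy)benzoic acid F2. With no free phenol left, the carboxylate of F2 is alkylated with bromide 2 under forcing conditions (K2CO3, DMF, 80 °C) to give octadecyl 2,3-bis(benzyloxy)benzoate F3. Hydrogenolysis of both benzyl ethers (H2 at 1 atm, Pd/C, EtOAc/THF, room temperature) leaves the alkyl ester untouched and delivers 4.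

**Further compounds**
F1 | step 1 | benzyl 2,3-bis(benzyloxy)benzoate | O=C(OCc1ccccc1)c1cccc(OCc2ccccc2)c1OCc1ccccc1
F2 | step 1 | 2,3-bis(benzyloxy)benzoic acid | OC(=O)c1cccc(OCc2ccccc2)c1OCc1ccccc1
F3 | step 1 | octadecyl 2,3-bis(benzyloxy)benzoate | CCCCCCCCCCCCCCCCCCOC(=O)c1cccc(OCc2ccccc2)c1OCc1ccccc1
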